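The route rests on cutting the bond between C2 of the γ-pyrone ring (ring C) and C1' of the guaiacyl ring B. C2 is the β-carbon of the C2=C3–C4=O enone and thus a natural acceptor. Once C3 bears oxygen, C2 also carries the only acidic vinylic C–H, flanked by O1 and the C3–O group. A hindered zinc amide removes this proton and reverses the polarity of C2. A Negishi coupling with a 4-benzyloxy-3-methoxyphenyl bromide then delivers the whole flavonol skeleton in one flask. The precursor is a 2-unsubstituted 3-benzoyloxy-5-hydroxy-7-methoxychromone, made in two steps. The ester/ether pair differentiates O3 from O4' for the final 3-O-sulfation.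

Key step: step 3

Remark: the target has no stereocentre, no stereogenic axis and no configurable double bond, so it is one achiral compound and no step has to control configuration. It is delivered in the drawn free hydrogen sulfate form, released from its salt in the last operation.

Step 1
Reactants: 1 1-(2,6-dihydroxy-4-methoxyphenyl)ethanone (2',6'-dihydroxy-4'-methoxyacetophenone)
Product: 2 (E)-3-(dimethylamino)-1-(2,6-dihydroxy-4-methoxyphenyl)prop-2-en-1-one
Conditions: DMF-DMA (1.5 equiv), toluene, 90 °C
Reagents that add atoms: N,N-dimethylformamide dimethyl acetal, COC(OC)N(C)C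
Why: Amide-acetal condensation (enaminone formation), in which the acidic methyl group of the aryl methyl ketone condenses with loss of two methanol to give the thermodynamically favoured E push-pull alkene, while the hydrogen-bonded phenols should escape O-methylation when the reagent is limited.

Step 2
Reactants: 2 (E)-3-(dimethylamino)-1-(2,6-dihydroxy-4-methoxyphenyl)prop-2-en-1-one
Product: 4 5-hydroxy-7-methoxy-4-oxo-4H-chromen-3-yl benzoate, via acyloxy enaminone 3 (not isolated)
Conditions: (BzO)2 (1.1 equiv), MeCN, 70 °C
Reagents that add atoms: dibenzoyl peroxide, O=C(OOC(=O)c1ccccc1)c1ccccc1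
Why: α-C–H acyloxylation of a tertiary enaminone with a diacyl peroxide followed by chromone annulation, in which the nucleophilic α-carbon takes up a benzoyloxy group from the O–O bond and one of the two equivalent ortho-phenols then adds to the β-carbon and expels dimethylamine (addition–elimination), so that no regiochemical question arises.

Step 3
Reactants: 4 5-hydroxy-7-methoxy-4-oxo-4H-chromen-3-yl benzoate; 5 1-(benzyloxy)-4-bromo-2-methoxybenzene
Product: 8 4'-O-benzylrhamnazin [2-(4-benzyloxy-3-methoxyphenyl)-3,5-dihydroxy-7-methoxy-4H-chromen-4-one], via C2-zincated chromone 6 (not isolated), via flavone benzoate 7 (not isolated)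
Conditions: TMPZnCl·LiCl (2.3 equiv), THF, 25 °C; then 5 (1.1 equiv), Pd(OAc)2 (2 mol%), SPhos (4 mol%), 50 °C; then pyrrolidine (5 equiv), 25 °C; 1 M HCl work-up
Reagents that add atoms: TMPZnCl·LiCl, CC1(C)CCCC(C)(C)N1[Zn]Cl.[Li+].[Cl-] (its ZnCl units are found in 6 and 7 only, not in 8)
Why: The first equivalent of the zinc amide converts the 5-OH into its zinc phenolate, and the second removes the C2–H of the γ-pyrone ring, the only acidic vinylic C–H because C3 is blocked and C2 is flanked by O1 and the withdrawing C3–O-benzoate, so the natural acceptor carbon of the enone becomes the donor 6. Pd(0)/SPhos inserts into the C–Br bond of 5, and transmetalation from C2–Zn with reductive elimination forms the C2–C1' bond (Negishi cross-coupling) to give 7, after which pyrrolidine aminolyses the activated enol benzoate and bares only O3 while O4' stays benzylated. The closest known reaction type is the regioselective C2-zincation of chromones with TMP-zinc bases followed by Negishi arylation to flavones. No ring is closed and no stereocentre is formed. The step needs metalation at C2 rather than at C6 or C8 of ring A and no attack on the ester, which the mild, hindered and non-nucleophilic zinc amide secures because it tolerates esters and does not metalate plain alkoxyarenes at 25 °C. The alkenylzinc chloride is too weak a nucleophile for an O-to-C benzoyl shift, and the aryl bromide has no ortho substituent that would slow the coupling.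

Step 4
Reactants: 8 4'-O-benzylrhamnazin
Product: 9 triethylammonium 2-(4-benzyloxy-3-methoxyphenyl)-5-hydroxy-7-methoxy-4-oxo-4H-chromen-3-yl sulfate
Conditions: SO3·NEt3 (4 equiv), DMF, 40 °C; Sephadex LH-20
Reagents that add atoms: sulfur trioxide–triethylamine complex, CC[N+](CC)(CC)S(=O)(=O)[O-]
Why: O-sulfation with an amine–sulfur trioxide complex, in which the enolic 3-OH reacts while the 5-OH, locked in a strong six-membered hydrogen bond to C4=O, resists such reagents and O4' is masked as its benzyl ether.

Step 5
Reactants: 9 triethylammonium 2-(4-benzyloxy-3-methoxyphenyl)-5-hydroxy-7-methoxy-4-oxo-4H-chromen-3-yl sulfate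
Product: 11 rhamnazin 3-O-sulfate (free hydrogen sulfate), via triethylammonium rhamnazin 3-sulfate 10 (not isolated)
Conditions: H2 (1 atm), 10% Pd/C, MeOH, 25 °C; filter; then Dowex 50WX8 (H+ form), H2O/MeOH, 0 °C, lyophilise
Reagents that add atoms: none
Why: Catalytic hydrogenolysis of the aryl benzyl ether under neutral conditions should leave the sulfate monoester salt, the aryl methyl ethers and the tetrasubstituted C2=C3 bond untouched, and cold cation exchange then replaces triethylammonium by a proton.

Compound list
1 | 1-(2,6-dihydroxy-4-methoxyphenyl)ethanone | CC(=O)c1c(O)cc(OC)cc1O | starting material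
2 | (E)-3-(dimethylamino)-1-(2,6-dihydroxy-4-methoxyphenyl)prop-2-en-1-one | CN(C)/C=C/C(=O)c1c(O)cc(OC)cc1O | intermediate
3 | (Z)-1-(dimethylamino)-3-(2,6-dihydroxy-4-methoxyphenyl)-3-oxoprop-1-en-2-yl benzoate (acyloxy enaminone) | CN(C)/C=C(OC(=O)c1ccccc1)/C(=O)c1c(O)cc(OC)cc1O | intermediate
4 | 5-hydroxy-7-methoxy-4-oxo-4H-chromen-3-yl benzoate | COc1cc(O)c2c(=O)c(OC(=O)c3ccccc3)coc2c1 | intermediate
5 | 1-(benzyloxy)-4-bromo-2-methoxybenzene | COc1cc(Br)ccc1OCc1ccccc1 | starting material
6 | 2-(chlorozincio)-5-(chlorozinciooxy)-7-methoxy-4-oxo-4H-chromen-3-yl benzoate (C2-zincated chromone) | COc1cc(O[Zn]Cl)c2c(=O)c(OC(=O)c3ccccc3)c([Zn]Cl)oc2c1 | intermediate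
7 | 2-(4-benzyloxy-3-methoxyphenyl)-5-(chlorozinciooxy)-7-methoxy-4-oxo-4H-chromen-3-yl benzoate (flavone benzoate, present as its 5-O-zinc phenolate) | COc1cc(O[Zn]Cl)c2c(=O)c(OC(=O)c3ccccc3)c(-c3ccc(OCc4ccccc4)c(OC)c3)oc2c1 | intermediate
8 | 4'-O-benzylrhamnazin, 2-(4-benzyloxy-3-methoxyphenyl)-3,5-dihydroxy-7-methoxy-4H-chromen-4-one | COc1cc(O)c2c(=O)c(O)c(-c3ccc(OCc4ccccc4)c(OC)c3)oc2c1 | intermediate
9 | triethylammonium 2-(4-benzyloxy-3-methoxyphenyl)-5-hydroxy-7-methoxy-4-oxo-4H-chromen-3-yl sulfate | COc1cc(O)c2c(=O)c(OS(=O)(=O)[O-])c(-c3ccc(OCc4ccccc4)c(OC)c3)oc2c1.CC[NH+](CC)CC | intermediate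
10 | triethylammonium rhamnazin 3-sulfate | COc1cc(O)c2c(=O)c(OS(=O)(=O)[O-])c(-c3ccc(O)c(OC)c3)oc2c1.CC[NH+](CC)CC | intermediate
11 | rhamnazin 3-O-sulfate, 5-hydroxy-2-(4-hydroxy-3-methoxyphenyl)-7-methoxy-4-oxo-4H-chromen-3-yl hydrogen sulfate | COc1cc(O)c2c(=O)c(OS(=O)(=O)O)c(-c3ccc(O)c(OC)c3)oc2c1 | target

Total step count: 5. Longest linear sequence: 5 steps (1 to 11); compound 5 enters as purchased.

Steps most likely to fail

Step 3. The zinc phenolate formed first at O5 pushes electron density into the pyrone, so the second deprotonation at C2 may stall. The C2-zinc species may also transmetalate slowly or shift the neighbouring benzoyl group from oxygen to carbon. The fallback sets out from 4 and uses C2 in its natural acceptor role. It is a Pd(II)-catalysed oxidative boron-Heck arylation (Pd(TFA)2, 1,10-phenanthroline, O2, DMF, 80 °C) with commercial [4-(benzyloxy)-3-methoxyphenyl]boronic acid F1. The aryl-palladium species should add across C2=C3 with the aryl group at C2. β-Hydride elimination by way of the oxygen-bound palladium enolate should then give 2-(4-benzyloxy-3-methoxyphenyl)-5-hydroxy-7-methoxy-4-oxo-4H-chromen-3-yl benzoate F2. Aminolysis with pyrrolidine in THF comes back to the route at 8.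

Step 2. The peroxide may oxidise the electron-rich phenol ring in competition with the enaminone. The released dimethylamine may also strip the enol benzoate as it forms. The fallback sets out from 2 and installs O3 by epoxidation instead of acyloxylation.
- Aqueous HCl in CH2Cl2 should cyclise 2 to 5-hydroxy-7-methoxy-4H-chromen-4-one F3.
- Dimethyldioxirane in acetone/CH2Cl2 at 0 °C should give racemic cis-fused 2,3-epoxy-5-hydroxy-7-methoxychroman-4-one F4.
- Catalytic TsOH should isomerise F4 to 3,5-dihydroxy-7-methoxy-4H-chromen-4-one F5.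
- Benzoyl chloride (1.0 equiv) in pyridine at 0 °C should acylate the non-chelated 3-OH and come back to the route at 4.

Step 4. The hindered, hydrogen-bonded 3-OH may react sluggishly. Forcing conditions may start sulfation at O5, and the ionic product may lose its sulfate during purification. The fallback sets out from 8 and carries the sulfate as a neutral, chromatographable diester.
- 2,2,2-Trichloroethyl chlorosulfate with Et3N and DMAP in THF should give 2-(4-benzyloxy-3-methoxyphenyl)-5-hydroxy-7-methoxy-4-oxo-4H-chromen-3-yl 2,2,2-trichloroethyl sulfate F6.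
- Pd/C with ammonium formate in MeOH should remove the trichloroethyl group reductively and the benzyl ether by transfer hydrogenolysis, giving ammonium rhamnazin 3-sulfate F7.
- Cold exchange on the H+ resin comes back to the route at 11.

Further compounds
F1 | step 3 | [4-(benzyloxy)-3-methoxyphenyl]boronic acid | COc1cc(B(O)O)ccc1OCc1ccccc1
F2 | step 3 | 2-(4-benzyloxy-3-methoxyphenyl)-5-hydroxy-7-methoxy-4-oxo-4H-chromen-3-yl benzoate | COc1cc(O)c2c(=O)c(OC(=O)c3ccccc3)c(-c3ccc(OCc4ccccc4)c(OC)c3)oc2c1
F3 | step 2 | 5-hydroxy-7-methoxy-4H-chromen-4-one | COc1cc(O)c2c(=O)ccoc2c1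
F4 | step 2 | racemic cis-fused 2,3-epoxy-5-hydroxy-7-methoxychroman-4-one (one enantiomer drawn) | COc1cc(O)c2C(=O)[C@@H]3O[C@@H]3Oc2c1
F5 | step 2 | 3,5-dihydroxy-7-methoxy-4H-chromen-4-one | COc1cc(O)c2c(=O)c(O)coc2c1
F6 | step 4 | 2-(4-benzyloxy-3-methoxyphenyl)-5-hydroxy-7-methoxy-4-oxo-4H-chromen-3-yl 2,2,2-trichloroethyl sulfate | COc1cc(O)c2c(=O)c(OS(=O)(=O)OCC(Cl)(Cl)Cl)c(-c3ccc(OCc4ccccc4)c(OC)c3)oc2c1
F7 | step 4 | ammonium rhamnazin 3-sulfate | COc1cc(O)c2c(=O)c(OS(=O)(=O)[O-])c(-c3ccc(O)c(OC)c3)oc2c1.[NH4+]
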